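**Retrosynthetic overview**
- Feature: in ring A (the cyclohexane), the exocyclic methylene carbon C2 sits between the quaternary carbon C1 (CH3 plus the two-carbon tether) and C3 (H, CH3). This pattern results when the enamine of an α-methyl aldehyde adds to the internal carbon of a terminal alkyne attached to a methyl-bearing stereocentre.
- Last disconnection: O1–C8a of pyran ring B. A (Z)-allylic tertiary alcohol displaces methoxide from a 2,5-dimethoxyquinone (ring C, from 1,2,4,5-tetramethoxybenzene). C4–C4a comes from a Sonogashira coupling.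
- The (S)-tertiary propargylic alcohol goes back through a Sharpless epoxy alcohol to a methyl ketone, and by two olefinations to (1S,3R)-1,3-dimethyl-2-methylidenecyclohexane-1-carbaldehyde.
- Key disconnection: C1–C2 of ring A. This is an amine/copper co-catalysed 6-exo-dig Conia-ene closure of (6R)-2,6-dimethyloct-7-ynal, made in three steps from (R)-citronellal, whose stereocentre becomes C3.
- Ring order: A (step 4), then C (introduced as the arene in step 13 and oxidised in step 15), then B (step 16).

Key step: step 4

Assumption: (R)-citronellal of high enantiomeric purity is used, because its stereocentre is the only source of absolute configuration in ring A.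

**Step 1**
Reactants: 1 (R)-citronellal [(3R)-3,7-dimethyloct-6-enal]
Product: 3 (3R)-3,7-dimethyloct-6-en-1-yne, via enol nonaflate 2 (not isolated)
Conditions: n-C4F9SO2F (1.2 equiv), P2-Et phosphazene base (2.4 equiv), DMF, −10 °C to rt
Reagents that add atoms: nonafluorobutane-1-sulfonyl fluoride, O=S(=O)(F)C(F)(F)C(F)(F)C(F)(F)C(F)(F)F (its atoms are held only in 2)
Why: One-pot aldehyde-to-alkyne conversion through the enol sulfonate, in which the base enolises the aldehyde, the sulfonyl fluoride traps the enolate on oxygen, and a second equivalent of base eliminates nonaflate from the 1-alkenyl sulfonate, which can only give the terminal alkyne, while the stereocentre (β to the carbonyl and never deprotonated) is carried over unchanged.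

**Step 2**
Reactants: 3 (3R)-3,7-dimethyloct-6-en-1-yne
Product: 5 (2E,6R)-2,6-dimethyloct-2-en-7-ynal, via allylic alcohol 4 (not isolated)
Conditions: SeO2 (0.3 equiv), t-BuOOH (2.5 equiv), salicylic acid (0.1 equiv), CH2Cl2, 0 °C to rt; crude, then MnO2 (15 equiv), CH2Cl2, rt
Reagents that add atoms: tert-butyl hydroperoxide, CC(C)(C)OO (oxygen, relayed by SeO2, O=[Se]=O)
Why: Riley allylic oxidation (ene reaction followed by [2,3]-sigmatropic shift) attacks the (E)-methyl group of the electron-rich trisubstituted alkene much faster than the propargylic C–H of a terminal alkyne, and MnO2 then converges the alcohol/aldehyde mixture on the (E)-enal.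

**Step 3**
Reactants: 5 (2E,6R)-2,6-dimethyloct-2-en-7-ynal
Product: 6 (6R)-2,6-dimethyloct-7-ynal (both C2 epimers)
Conditions: Hantzsch ester (diethyl 2,6-dimethyl-1,4-dihydropyridine-3,5-dicarboxylate, 1.2 equiv), Bn2NH·CF3CO2H (20 mol %), THF, 40 °C
Reagents that add atoms: none
Why: Iminium-catalysed transfer hydrogenation delivers hydride only to the β-carbon of the activated enal and leaves the terminal alkyne alone, whereas a copper hydride reagent would hydrocuprate or metalate that alkyne, and the mixture formed at C2 does not matter because this centre is erased in the enamine of step 4.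

**Step 4**
Reactants: 6 (6R)-2,6-dimethyloct-7-ynal (both C2 epimers)
Product: 9 (1S,3R)-1,3-dimethyl-2-methylidenecyclohexane-1-carbaldehyde, via N-cyclohexyl enamine 7 (not isolated), via cyclised N-cyclohexyl aldimine 8 (not isolated)
Conditions: Cu(OTf)2 (10 mol %), PPh3 (40 mol %), cyclohexylamine (20 mol %), degassed ClCH2CH2Cl (0.05 M), 50 °C; aq. NH4Cl work-up
Reagents that add atoms: cyclohexylamine, NC1CCCCC1 (held only in 7 and 8); water, O (carbonyl oxygen of 9 on hydrolysis of 8)
Why: Cyclohexylamine condenses with either C2 epimer of 6 to the same trisubstituted enamine 7, PPh3 reduces Cu(OTf)2 in situ to a cationic monovalent copper–phosphine π-acid that binds the terminal alkyne, the enamine α-carbon adds anti to the internal alkyne carbon, and protodemetalation of the vinylcopper followed by hydrolysis of aldimine 8 by the water of condensation releases 9 and both catalysts. The closest known reaction type is the amine and copper co-catalysed Conia-ene-type carbocyclisation of α-branched formyl alkynes to α-quaternary methylenecycloalkanes, routine for five-membered rings and less documented for six-membered ones, which is why loading and temperature are raised. Ring A closes in the 6-exo-dig mode, because the copper-bound terminal alkyne is polarised towards its substituted carbon and 7-endo attack at the CH terminus would need a longer reach. The new quaternary centre C1 is controlled by the resident C3 centre through a chair-like transition state: as C1 carries two carbon substituents, an axial C3 methyl would always face a syn-axial carbon group, so the C3 methyl stays equatorial even at the price of some allylic strain against the copper, which lies anti to C1 and hence on the C3 side. The extended CH–NHCy arm of the enamine is then expected to take the equatorial site at C1 and leave the C1 methyl axial, trans to the C3 methyl, which is the (1S,3R) isomer; this second preference is the weaker one, so the C1 epimer is removed by chromatography of 9, and the bias can be raised by exchanging PPh3 for the matched enantiomer of an atropisomeric bisphosphine or cyclohexylamine for a matched chiral primary amine. The step also needs the alkene to stay exocyclic and C3 to stay untouched, which the amine-buffered aprotic medium and the lack of any acidic C–H at C1 or C3 of 9 secure, and it needs cyclisation to outrun aldehyde–amine–alkyne coupling, which the hindered α-branched aldimine and the dilution favour.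

**Step 5**
Reactants: 9 (1S,3R)-1,3-dimethyl-2-methylidenecyclohexane-1-carbaldehyde; 10 dimethyl (2-oxopropyl)phosphonate
Product: 11 (3E)-4-[(1R,3R)-1,3-dimethyl-2-methylidenecyclohexyl]but-3-en-2-one
Conditions: NaH (1.3 equiv), 10 (1.4 equiv), THF, 0 °C; then 9, rt to reflux
Reagents that add atoms: dimethyl (2-oxopropyl)phosphonate 10, COP(=O)(CC(C)=O)OC
Why: Horner–Wadsworth–Emmons olefination of a non-enolisable neopentyl-type aldehyde with a stabilised keto-phosphonate anion gives the (E)-enone, with heating to compensate for the hindrance, and the descriptor at C1 changes to R only through the change of substituent priorities.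

**Step 6**
Reactants: 11 (3E)-4-[(1R,3R)-1,3-dimethyl-2-methylidenecyclohexyl]but-3-en-2-one
Product: 12 4-[(1R,3R)-1,3-dimethyl-2-methylidenecyclohexyl]butan-2-one
Conditions: [(Ph3P)CuH]6 (0.3 equiv), H2O (5 equiv), degassed toluene, rt
Reagents that add atoms: none
Why: Conjugate reduction by the phosphine-stabilised copper hydride hexamer is selective for the enone C=C (the copper enolate is protonated by water) and spares both the ketone and the hindered isolated 1,1-disubstituted alkene, and no alkyne is present at this stage.

**Step 7**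
Reactants: 12 4-[(1R,3R)-1,3-dimethyl-2-methylidenecyclohexyl]butan-2-one; 13 triethyl phosphonoacetate
Product: 14 ethyl (2E)-5-[(1R,3R)-1,3-dimethyl-2-methylidenecyclohexyl]-3-methylpent-2-enoate
Conditions: NaH (2 equiv), 13 (2.2 equiv), THF, 0 °C; then 12, rt to 50 °C; chromatographic removal of the (Z)-isomer
Reagents that add atoms: triethyl phosphonoacetate 13, CCOC(=O)CP(=O)(OCC)OCC
Why: Horner–Wadsworth–Emmons olefination of a methyl ketone favours the (E)-trisubstituted enoate with the longer chain trans to the ester, and the minor (Z)-isomer must be removed here because alkene geometry is translated into carbinol configuration in step 9.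

**Step 8**
Reactants: 14 ethyl (2E)-5-[(1R,3R)-1,3-dimethyl-2-methylidenecyclohexyl]-3-methylpent-2-enoate
Product: 15 (2E)-5-[(1R,3R)-1,3-dimethyl-2-methylidenecyclohexyl]-3-methylpent-2-en-1-ol
Conditions: i-Bu2AlH (2.5 equiv), CH2Cl2, −78 °C; aq. potassium sodium tartrate
Reagents that add atoms: none
Why: 1,2-Reduction of a conjugated ester by i-Bu2AlH stops at the allylic alcohol and touches neither alkene nor the alkene geometry.

**Step 9**
Reactants: 15 (2E)-5-[(1R,3R)-1,3-dimethyl-2-methylidenecyclohexyl]-3-methylpent-2-en-1-ol
Product: 16 [(2S,3S)-3-{2-[(1R,3R)-1,3-dimethyl-2-methylidenecyclohexyl]ethyl}-3-methyloxiran-2-yl]methanol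
Conditions: Ti(OiPr)4 (10 mol %), L-(+)-diethyl tartrate (12 mol %), t-BuOOH (2 equiv, decane), 4 Å MS, CH2Cl2, −20 °C
Reagents that add atoms: tert-butyl hydroperoxide, CC(C)(C)OO
Why: In the Sharpless asymmetric epoxidation the titanium–tartrate complex binds the allylic alcohol, so only that alkene reacts, and with L-(+)-tartrate an (E)-3-alkyl-3-methyl allylic alcohol of the geraniol type gives the (2S,3S)-epoxy alcohol, which fixes the future C2 of ring B under reagent control.

**Step 10**
Reactants: 16 [(2S,3S)-3-{2-[(1R,3R)-1,3-dimethyl-2-methylidenecyclohexyl]ethyl}-3-methyloxiran-2-yl]methanol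
Product: 17 (2S,3R)-3-(chloromethyl)-2-{2-[(1R,3R)-1,3-dimethyl-2-methylidenecyclohexyl]ethyl}-2-methyloxirane
Conditions: PPh3 (1.5 equiv), NaHCO3 (0.3 equiv), CCl4, reflux
Reagents that add atoms: tetrachloromethane, ClC(Cl)(Cl)Cl
Why: Buffered Appel chlorination replaces the primary hydroxyl by SN2 at CH2, so neither epoxide carbon is touched and the descriptor at the CH carbon changes only through priorities.

**Step 11**
Reactants: 17 (2S,3R)-3-(chloromethyl)-2-{2-[(1R,3R)-1,3-dimethyl-2-methylidenecyclohexyl]ethyl}-2-methyloxirane
Product: 19 (3S)-5-[(1R,3R)-1,3-dimethyl-2-methylidenecyclohexyl]-3-methylpent-1-yn-3-ol, via lithium chlorovinyl alkoxide 18 (not isolated)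
Conditions: n-BuLi (3.5 equiv), THF, −78 to −30 °C; then H2O
Reagents that add atoms: n-butyllithium, [Li]CCCC (lithium held only in 18)
Why: Base-induced double elimination of a 2,3-epoxy chloride, in which deprotonation at CH2Cl opens the epoxide by β-elimination to 18, dehydrochlorination gives the alkyne and the third equivalent is taken up by the acetylide, never breaks the C–O bond at the tertiary carbon, so the (S) configuration is retained.

**Step 12**
Reactants: 20 1,2,4,5-tetramethoxybenzene
Product: 22 3-iodo-1,2,4,5-tetramethoxybenzene, via aryllithium 21 (not isolated)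
Conditions: n-BuLi (1.1 equiv), THF, 0 °C to rt; I2 (1.2 equiv), −78 °C to rt
Reagents that add atoms: iodine, II; n-butyllithium, [Li]CCCC (lithium held only in 21)
Why: Directed ortho-lithiation between two methoxy groups (the two free ring positions are equivalent) followed by iodinolysis gives a single mono-iodide without exposing the easily oxidised arene to an electrophilic oxidant.

**Step 13**
Reactants: 19 (3S)-5-[(1R,3R)-1,3-dimethyl-2-methylidenecyclohexyl]-3-methylpent-1-yn-3-ol; 22 3-iodo-1,2,4,5-tetramethoxybenzene
Product: 23 (3S)-5-[(1R,3R)-1,3-dimethyl-2-methylidenecyclohexyl]-3-methyl-1-(2,3,5,6-tetramethoxyphenyl)pent-1-yn-3-ol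
Conditions: PdCl2(PPh3)2 (5 mol %), CuI (10 mol %), Et3N–DMF 1:1, degassed, 60 °C
Reagents that add atoms: 3-iodo-1,2,4,5-tetramethoxybenzene 22, COc1cc(OC)c(OC)c(I)c1OC
Why: Free tertiary propargylic alcohols are standard partners in Sonogashira coupling, and the iodide with gentle heating is chosen because oxidative addition into an electron-rich, doubly ortho-substituted ring is slow.

**Step 14**
Reactants: 23 (3S)-5-[(1R,3R)-1,3-dimethyl-2-methylidenecyclohexyl]-3-methyl-1-(2,3,5,6-tetramethoxyphenyl)pent-1-yn-3-ol
Product: 24 (1Z,3S)-5-[(1R,3R)-1,3-dimethyl-2-methylidenecyclohexyl]-3-methyl-1-(2,3,5,6-tetramethoxyphenyl)pent-1-en-3-ol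
Conditions: H2 (1 atm), Pd/CaCO3 poisoned with Pb(OAc)2 (Lindlar catalyst), quinoline, EtOAc, rt, stopped at one equivalent of H2
Reagents that add atoms: none
Why: Lindlar semihydrogenation adds H2 syn to give the (Z)-alkene that later brings the hydroxyl within reach of ring C, and the poisoned catalyst leaves the hindered exocyclic alkene alone.

**Step 15**
Reactants: 24 (1Z,3S)-5-[(1R,3R)-1,3-dimethyl-2-methylidenecyclohexyl]-3-methyl-1-(2,3,5,6-tetramethoxyphenyl)pent-1-en-3-ol
Product: 25 3-{(1Z,3S)-5-[(1R,3R)-1,3-dimethyl-2-methylidenecyclohexyl]-3-hydroxy-3-methylpent-1-en-1-yl}-2,5-dimethoxycyclohexa-2,5-diene-1,4-dione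
Conditions: (NH4)2Ce(NO3)6 (2.5 equiv), MeCN–H2O 3:1, 0 °C, 10 min; rapid extractive work-up, dark
Reagents that add atoms: water, O (both quinone carbonyl oxygens)
Why: Oxidative demethylation of a para-dimethoxy pair by tetravalent cerium is very fast on this electron-rich ring, the mirror plane through the substituted and the unsubstituted ring carbons makes both possible para pairs give the same 2,5-dimethoxyquinone, and the short cold exposure is meant to spare the tertiary allylic alcohol and both alkenes.

**Step 16**
Reactants: 25 3-{(1Z,3S)-5-[(1R,3R)-1,3-dimethyl-2-methylidenecyclohexyl]-3-hydroxy-3-methylpent-1-en-1-yl}-2,5-dimethoxycyclohexa-2,5-diene-1,4-dione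
Product: 26 metachromin E [(2S)-2-{2-[(1R,3R)-1,3-dimethyl-2-methylidenecyclohexyl]ethyl}-6-methoxy-2-methyl-2H-chromene-5,8-dione]
Conditions: Cs2CO3 (0.2 equiv), 4 Å MS, MeCN, rt, dark
Reagents that add atoms: none
Why: Intramolecular addition–elimination (vinylogous transesterification, 6-endo-trig) of the (Z)-held tertiary alkoxide occurs at the methoxy-bearing quinone carbon next to the side chain, which is the position where oxygen nucleophiles are known to displace methoxide in 3-substituted 2,5-dimethoxyquinones, the sieves take up the methanol, and the carbinol C–O bond stays intact so the (S) centre is retained.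

**Compound list**
1 | (R)-citronellal, (3R)-3,7-dimethyloct-6-enal | O=CC[C@H](C)CCC=C(C)C | starting material
2 | (3R)-3,7-dimethylocta-1,6-dien-1-yl nonafluorobutane-1-sulfonate (E/Z mixture) | O=S(=O)(OC=C[C@H](C)CCC=C(C)C)C(F)(F)C(F)(F)C(F)(F)C(F)(F)F | intermediate
3 | (3R)-3,7-dimethyloct-6-en-1-yne | C#C[C@H](C)CCC=C(C)C | intermediate
4 | (2E,6R)-2,6-dimethyloct-2-en-7-yn-1-ol | C#C[C@H](C)CC/C=C(\C)CO | intermediate
5 | (2E,6R)-2,6-dimethyloct-2-en-7-ynal | C#C[C@H](C)CC/C=C(\C)C=O | intermediate
6 | (6R)-2,6-dimethyloct-7-ynal (both C2 epimers) | C#C[C@H](C)CCCC(C)C=O | intermediate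
7 | N-[(6R)-2,6-dimethyloct-1-en-7-yn-1-yl]cyclohexanamine (E/Z mixture) | C#C[C@H](C)CCCC(C)=CNC1CCCCC1 | intermediate
8 | N-cyclohexyl-1-[(1S,3R)-1,3-dimethyl-2-methylidenecyclohexyl]methanimine | C=C1[C@H](C)CCC[C@]1(C)C=NC2CCCCC2 | intermediate
9 | (1S,3R)-1,3-dimethyl-2-methylidenecyclohexane-1-carbaldehyde | C=C1[C@H](C)CCC[C@]1(C)C=O | intermediate
10 | dimethyl (2-oxopropyl)phosphonate | COP(=O)(CC(C)=O)OC | starting material
11 | (3E)-4-[(1R,3R)-1,3-dimethyl-2-methylidenecyclohexyl]but-3-en-2-one | C=C1[C@H](C)CCC[C@]1(C)/C=C/C(C)=O | intermediate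
12 | 4-[(1R,3R)-1,3-dimethyl-2-methylidenecyclohexyl]butan-2-one | C=C1[C@H](C)CCC[C@]1(C)CCC(C)=O | intermediate
13 | triethyl phosphonoacetate | CCOC(=O)CP(=O)(OCC)OCC | starting material
14 | ethyl (2E)-5-[(1R,3R)-1,3-dimethyl-2-methylidenecyclohexyl]-3-methylpent-2-enoate | C=C1[C@H](C)CCC[C@]1(C)CC/C(C)=C/C(=O)OCC | intermediate
15 | (2E)-5-[(1R,3R)-1,3-dimethyl-2-methylidenecyclohexyl]-3-methylpent-2-en-1-ol | C=C1[C@H](C)CCC[C@]1(C)CC/C(C)=C/CO | intermediate
16 | [(2S,3S)-3-{2-[(1R,3R)-1,3-dimethyl-2-methylidenecyclohexyl]ethyl}-3-methyloxiran-2-yl]methanol | C=C1[C@H](C)CCC[C@]1(C)CC[C@]2(C)O[C@H]2CO | intermediate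
17 | (2S,3R)-3-(chloromethyl)-2-{2-[(1R,3R)-1,3-dimethyl-2-methylidenecyclohexyl]ethyl}-2-methyloxirane | C=C1[C@H](C)CCC[C@]1(C)CC[C@]2(C)O[C@H]2CCl | intermediate
18 | lithium (3S)-1-chloro-5-[(1R,3R)-1,3-dimethyl-2-methylidenecyclohexyl]-3-methylpent-1-en-3-olate | C=C1[C@H](C)CCC[C@]1(C)CC[C@@](O[Li])(C)C=CCl | intermediate
19 | (3S)-5-[(1R,3R)-1,3-dimethyl-2-methylidenecyclohexyl]-3-methylpent-1-yn-3-ol | C=C1[C@H](C)CCC[C@]1(C)CC[C@@](O)(C)C#C | intermediate
20 | 1,2,4,5-tetramethoxybenzene | COc1cc(OC)c(OC)cc1OC | starting material
21 | (2,3,5,6-tetramethoxyphenyl)lithium | [Li]c1c(OC)c(OC)cc(OC)c1OC | intermediate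
22 | 3-iodo-1,2,4,5-tetramethoxybenzene | COc1cc(OC)c(OC)c(I)c1OC | intermediate
23 | (3S)-5-[(1R,3R)-1,3-dimethyl-2-methylidenecyclohexyl]-3-methyl-1-(2,3,5,6-tetramethoxyphenyl)pent-1-yn-3-ol | C=C1[C@H](C)CCC[C@]1(C)CC[C@@](O)(C)C#Cc2c(OC)c(OC)cc(OC)c2OC | intermediate
24 | (1Z,3S)-5-[(1R,3R)-1,3-dimethyl-2-methylidenecyclohexyl]-3-methyl-1-(2,3,5,6-tetramethoxyphenyl)pent-1-en-3-ol | C=C1[C@H](C)CCC[C@]1(C)CC[C@@](O)(C)/C=C\c2c(OC)c(OC)cc(OC)c2OC | intermediate
25 | 3-{(1Z,3S)-5-[(1R,3R)-1,3-dimethyl-2-methylidenecyclohexyl]-3-hydroxy-3-methylpent-1-en-1-yl}-2,5-dimethoxycyclohexa-2,5-diene-1,4-dione | C=C1[C@H](C)CCC[C@]1(C)CC[C@@](O)(C)/C=C\C2=C(OC)C(=O)C=C(OC)C2=O | intermediate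
26 | metachromin E, (2S)-2-{2-[(1R,3R)-1,3-dimethyl-2-methylidenecyclohexyl]ethyl}-6-methoxy-2-methyl-2H-chromene-5,8-dione | C=C1[C@H](C)CCC[C@]1(C)CC[C@@]1(C)C=CC2=C(O1)C(=O)C=C(OC)C2=O | target

**Total step count:** 16.
**Longest linear sequence:** 15 (steps 1–11 and 13–16). Step 12 is the one-step side branch.

**Steps most likely to fail**

1. **Step 4.**
   - What may go wrong: the 6-exo closure may be too slow on a chain without geminal substituents. Aldehyde–amine–alkyne coupling, oxidative alkyne dimerisation or drift of the exocyclic alkene into the ring could then take over. The facial bias at the enamine carbon may also be weak.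
   - Fallback: it sets out from 6. O-Silylation (TBSOTf, Et3N, CH2Cl2, 0 °C) should give the tert-butyldimethylsilyl enol ether F1 as an E/Z mixture. A cationic monovalent gold catalyst ((Ph3P)AuCl/AgBF4, 5 mol %, CH2Cl2–H2O 10:1, rt to 40 °C) then drives the known 6-exo-dig carbocyclisation of a silyl enol ether onto a terminal alkyne, with water taking up the silyl group. The route is rejoined at 9.
   - What changes: the nucleophile is preformed and stoichiometric, and no amine or copper acetylide chemistry can compete. Any C1 epimer would again be separated at 9.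

2. **Step 15.**
   - What may go wrong: the acidic oxidant may ionise the tertiary allylic carbinol while the ring is still electron-rich. That would mean loss of configuration at the carbinol carbon, allylic transposition or dehydration.
   - Fallback: it sets out from 24. Constant-current anodic oxidation (Pt anode, 1 % KOH in MeOH, 0 °C), the known two-electron anodic methoxylation of para-dimethoxyarenes, should give the quinone bis(dimethyl ketal) F2 in a basic medium. Once the ring is no longer aromatic, brief hydrolysis (aqueous oxalic acid, THF, 0 °C) releases the quinone. The route is rejoined at 25.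

3. **Step 16.**
   - What may go wrong: the tertiary alkoxide may add reversibly, with methoxide returning and reopening ring B. The quinone may also degrade under base before closure.
   - Fallback: it exchanges the leaving group and sets out from 25. KOH (2 M, MeOH–H2O, 0 °C, then acidification) displaces the same hindered methoxy group by hydroxide, the known selective mono-hydrolysis of 3-substituted 2,5-dimethoxyquinones, to give the hydroxyquinone F3. Tf2O and 2,6-lutidine (CH2Cl2, −78 °C) sulfonylate only the acidic quinone hydroxyl to give the quinonyl triflate F4. Et3N on warming lets the tertiary alcohol displace triflate irreversibly by addition–elimination, with the carbinol C–O bond intact. The route is rejoined at 26.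

**Further compounds**
F1 | step 4 | tert-butyl{[(6R)-2,6-dimethyloct-1-en-7-yn-1-yl]oxy}dimethylsilane (E/Z mixture) | C#C[C@H](C)CCCC(C)=CO[Si](C)(C)C(C)(C)C
F2 | step 15 | (1Z,3S)-5-[(1R,3R)-1,3-dimethyl-2-methylidenecyclohexyl]-1-(2,3,3,5,6,6-hexamethoxycyclohexa-1,4-dien-1-yl)-3-methylpent-1-en-3-ol | C=C1[C@H](C)CCC[C@]1(C)CC[C@@](O)(C)/C=C\C2=C(OC)C(OC)(OC)C=C(OC)C2(OC)OC
F3 | step 16 | 3-{(1Z,3S)-5-[(1R,3R)-1,3-dimethyl-2-methylidenecyclohexyl]-3-hydroxy-3-methylpent-1-en-1-yl}-2-hydroxy-5-methoxycyclohexa-2,5-diene-1,4-dione | C=C1[C@H](C)CCC[C@]1(C)CC[C@@](O)(C)/C=C\C2=C(O)C(=O)C=C(OC)C2=O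
F4 | step 16 | 2-{(1Z,3S)-5-[(1R,3R)-1,3-dimethyl-2-methylidenecyclohexyl]-3-hydroxy-3-methylpent-1-en-1-yl}-4-methoxy-3,6-dioxocyclohexa-1,4-dien-1-yl trifluoromethanesulfonate | C=C1[C@H](C)CCC[C@]1(C)CC[C@@](O)(C)/C=C\C2=C(OS(=O)(=O)C(F)(F)F)C(=O)C=C(OC)C2=O
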